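3 questions stand for maple, and this is what I have:

common to all: substrate 0.050 M; gas 19 mM (held)
- maple: second nucleophile 1.5 equiv; the very flask that is asked about, followed so far
- flask: second nucleophile 1.50 equiv; time 5.0 d
maple run (percent of the substrate charged)

| time / h | target / % | other capture product / % |
|---|---|---|
| 3.00 | 0 | 9.1 |
| 10.0 | 1.1 | 22.9 |
| 15.0 | 0.3 | 29.0 |
| 25.0 | 0.9 | 34.8 |
| 40.0 | 3.3 | 41.3 |
| 50.0 | 1.9 | 43.5 |

(each reading ± 1 percentage point)
- share of target in target plus other capture product at 25 min
- share of target in target plus other capture product at 5.0 d
- which of target and other capture product there is more of at 5.0 d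
- at the start none of the gas is in solution

I follow one molecule of substrate to its capture and assume one fork: dissolved gas or second nucleophile, each taken in proportion to its concentration. Single target readings drown in the scatter, so I add them. Target sums to 7.50% and other capture product to 180.6%, odds of 0.0415, uncertain by 32.7% of their value. Second nucleophile averages about 64.1 mM between charge and last reading. My selectivity factor is g = 0.140, the odds times c(second nucleophile) over c(gas).

From below, the low end of g with second nucleophile at full charge and gas at its saturation value of 19 mM gives a share of 2.34% at 5.0 d. From above, the high end with second nucleophile lowered by a full capture of the substrate gives 12.4%. The readings flatten, so I tighten this with what remains at 50.0 h, to 6.22%. At 25 min I expect between zero and 4.50%, since gas starts at none. Other capture product leads, as the share stays under half.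

The forecast gives 1%, 10% and other capture product, on the ground that “other capture product plateaus while target keeps draining slowly”. Its 10% stands above my tightened bound and inside the loose one.

    gas ⇌ first nucleophile, rate k1*(csat - [first nucleophile]) (kL = 6.03 × 10⁻⁴ s⁻¹)
    intermediate → solvolysis product (k = 0.00430 s⁻¹)
    substrate → intermediate (k = 1.19 × 10⁻⁵ s⁻¹)
    first nucleophile + intermediate → target (k = 0.365 M⁻¹ s⁻¹)
    intermediate → side product (k = 2.38 × 10⁻⁵ s⁻¹)
    2 substrate → homo dimer (k = 2.97 × 10⁻⁴ M⁻¹ s⁻¹)
    second nucleophile + intermediate → other capture product (k = 2.01 M⁻¹ s⁻¹)

Maple gives 1.55% at 25 min and 5.04% at 5.0 d, with 2.44% of target against 46.0% of other capture product, so all 3 forecast answers hold within their margins. At 5.0 d, second nucleophile uses intermediate 15 times as fast as first nucleophile does. With 69% of second nucleophile left, g gives a molecule choosing then a target chance of 4.87%.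

In a neighbour of maple charged with 0.600 equiv of second nucleophile, g with a mean of 20.3 mM gives a share of 11.6%. That flask computes to 15.2%, with 6.92% of target against 38.6% of other capture product, so the lead stays.

The earlier runs and the new flask come from a simulation with made-up constants, noise included.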